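**Retrosynthetic overview**

1. Target 16 ⇐ 15 (desilylation) ⇐ 12 (Claisen–Cope relay, two [3,3] shifts, of a 5-O-prenyl group to C8) ⇐ 10 + prenol 11 (Mitsunobu) ⇐ 9 (hydrogenolysis of the spare benzyl ether on O5).
2. 9 ⇐ 8: ring C is closed by forming C2–C3 in an enantioselective dirhodium-carbenoid 1,6 C–H insertion, which also sets C2, the only stereocenter. Rings A and B are bought (acetophenone 5, isovanillin 1); ring C is the only ring formed.
3. Enabling feature: the O1–CH2 benzylic methylene that becomes C2. Its C–H bonds are made hydridic by O1 and by the para-methoxyphenyl ring B, and they lie 1,6 to the carbenoid carbon (future C3) on the acyl group of ring A.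
4. 8 ⇐ 6 (deacylative diazo transfer) ⇐ 5 + 2 × 4: in the Cs-symmetric bis(benzyl ether) both ortho oxygens are identical, so one benzyl group becomes C2 plus ring B and the other protects O5.
5. 4 ⇐ 1 (silylation, reduction, bromination).

Key step: step 6

Assumption: the sense of induction of the chiral dirhodium catalyst in step 6 cannot be fixed in advance; the first run would show which of the two mirror-image forms of Rh2(PTTL)4 leads to the (2S) product.

**Route**

Step 1
Reactants: 1 isovanillin (3-hydroxy-4-methoxybenzaldehyde)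
Product: 2 4-methoxy-3-(triisopropylsilyloxy)benzaldehyde
Conditions: TIPSCl, imidazole, DMF, rt
Reagents that add atoms: chlorotri(propan-2-yl)silane (TIPSCl), CC(C)[Si](Cl)(C(C)C)C(C)C
Why: Imidazole-promoted silylation of the only hydroxyl group gives a bulky aryl silyl ether that should survive carbonate base, lithium amide, carbenoid, hydrogenation and Mitsunobu conditions and leave under buffered fluoride at the end.

Step 2
Reactants: 2 4-methoxy-3-(triisopropylsilyloxy)benzaldehyde
Product: 3 [4-methoxy-3-(triisopropylsilyloxy)phenyl]methanol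
Conditions: NaBH4, MeOH, 0 °C
Reagents that add atoms: none
Why: Hydride reduction of the aryl aldehyde by NaBH4 should be clean, the aryl silyl ether being inert to borohydride at 0 °C.

Step 3
Reactants: 3 [4-methoxy-3-(triisopropylsilyloxy)phenyl]methanol
Product: 4 4-methoxy-3-(triisopropylsilyloxy)benzyl bromide
Conditions: CBr4, PPh3, CH2Cl2, 0 °C
Reagents that add atoms: tetrabromomethane (CBr4), BrC(Br)(Br)Br
Why: The Appel reaction converts the electron-rich benzylic alcohol into the bromide under neutral conditions that spare the silyl ether; the labile bromide would be used directly.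

Step 4
Reactants: 5 1-(2,6-dihydroxy-4-methoxyphenyl)ethanone (2',6'-dihydroxy-4'-methoxyacetophenone); 4 4-methoxy-3-(triisopropylsilyloxy)benzyl bromide (2.2 equiv)
Product: 6 1-{4-methoxy-2,6-bis[(4-methoxy-3-(triisopropylsilyloxy)benzyl)oxy]phenyl}ethanone
Conditions: K2CO3, DMF, 50 °C
Reagents that add atoms: none
Why: Double Williamson etherification of both phenoxide oxygens (the second, hydrogen-bonded one needs the polar solvent and warming) with the reactive benzylic bromide gives a Cs-symmetric bis-ether, so no regiochemical question arises.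

Step 5
Reactants: 6 1-{4-methoxy-2,6-bis[(4-methoxy-3-(triisopropylsilyloxy)benzyl)oxy]phenyl}ethanone
Product: 8 2-diazo-1-{4-methoxy-2,6-bis[(4-methoxy-3-(triisopropylsilyloxy)benzyl)oxy]phenyl}ethanone, via trifluoroacetyl diketone 7 (not isolated)
Conditions: LiHMDS, THF, −78 °C; CF3CO2CH2CF3, −78 °C; 5% HCl work-up; then p-ABSA, Et3N, H2O, MeCN, rt
Reagents that add atoms: 4-acetamidobenzenesulfonyl azide (p-ABSA), CC(=O)Nc1ccc(cc1)S(=O)(=O)N=[N+]=[N-]; 2,2,2-trifluoroethyl trifluoroacetate, O=C(OCC(F)(F)F)C(F)(F)F (its trifluoroacetyl group stays only in intermediate 7)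
Why: In the Danheiser detrifluoroacetylative diazo transfer the kinetic lithium enolate of the methyl ketone is C-trifluoroacetylated to the activated 1,3-diketone 7, which takes the diazo group from the sulfonyl azide and loses its trifluoroacetyl group as the N-sulfonyl trifluoroacetamide to give the terminal diazoketone.

Step 6
Reactants: 8 2-diazo-1-{4-methoxy-2,6-bis[(4-methoxy-3-(triisopropylsilyloxy)benzyl)oxy]phenyl}ethanone
Product: 9 (2S)-7-methoxy-5-{[4-methoxy-3-(triisopropylsilyloxy)benzyl]oxy}-2-[4-methoxy-3-(triisopropylsilyloxy)phenyl]chroman-4-one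
Conditions: Rh2(PTTL)4 (dirhodium tetrakis[N-phthaloyl-tert-leucinate], 1 mol %; the enantiomer that gives (2S)-9), CH2Cl2, 0 °C to rt, slow addition of 8
Reagents that add atoms: none
Why: Rh2(PTTL)4 expels N2 from 8 to give an electrophilic rhodium carbenoid at the future C3, which inserts in a concerted but asynchronous, hydride-transfer-like three-centre transition state into a benzylic O–CH2 C–H bond six atoms away (the future C2), forming the C2–C3 bond and releasing the catalyst. The closest known reaction type is the intramolecular C–H insertion of ortho-alkoxyaryl α-diazoketones to chroman-4-ones under chiral dirhodium tetracarboxylate catalysis. Ring C is closed as a six-membered ring in the 1,6-insertion mode through a chair-like transition state with the ring B aryl group pseudo-equatorial. C2, the only new stereocenter, is set under catalyst control: the chiral phthalimido-tert-leucinate ligand wall distinguishes the two enantiotopic hydrogens of the O–CH2 group, and because 8 is Cs-symmetric the same-sense hydrogen of either benzyl ether leads to the same (S) product. The step needs chemoselectivity for C–H insertion over oxonium-ylide formation at the ether oxygen with [1,2]-benzyl shift, over O–H insertion and over carbene dimerisation; the hydridic C–H bond flanked by O1 and the para-methoxyphenyl ring, the low nucleophilicity of aryl ether oxygens conjugated to the acyl group, the absence of any free hydroxyl (both ortho oxygens carry the same benzyl group) and slow addition at high dilution should secure it. Site selectivity is not at stake, since the two benzyl ethers are equivalent and no other sp3 C–H bond can reach the carbenoid through a five- or six-membered transition state.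

Step 7
Reactants: 9 (2S)-7-methoxy-5-{[4-methoxy-3-(triisopropylsilyloxy)benzyl]oxy}-2-[4-methoxy-3-(triisopropylsilyloxy)phenyl]chroman-4-one
Product: 10 (2S)-5-hydroxy-7-methoxy-2-[4-methoxy-3-(triisopropylsilyloxy)phenyl]chroman-4-one
Conditions: H2 (1 atm), 10% Pd/C, EtOAc, rt
Reagents that add atoms: none
Why: Heterogeneous hydrogenolysis should cleave the primary benzylic aryl ether on O5 much faster than the cyclic secondary benzylic C2–O1 bond or the ketone, under neutral conditions that leave C2 untouched and at a stage where no alkene is present.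

Step 8
Reactants: 10 (2S)-5-hydroxy-7-methoxy-2-[4-methoxy-3-(triisopropylsilyloxy)phenyl]chroman-4-one; 11 3-methylbut-2-en-1-ol (prenol)
Product: 12 (2S)-7-methoxy-2-[4-methoxy-3-(triisopropylsilyloxy)phenyl]-5-[(3-methylbut-2-en-1-yl)oxy]chroman-4-one
Conditions: PPh3, DIAD, THF, 0 °C to rt
Reagents that add atoms: none
Why: Mitsunobu etherification alkylates the chelated, weakly nucleophilic 5-OH by SN2 attack at the primary allylic carbon of activated prenol under essentially neutral conditions, avoiding the base that could open the flavanone to a chalcone and scramble C2.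

Step 9
Reactants: 12 (2S)-7-methoxy-2-[4-methoxy-3-(triisopropylsilyloxy)phenyl]-5-[(3-methylbut-2-en-1-yl)oxy]chroman-4-one
Product: 15 (2S)-5-hydroxy-7-methoxy-2-[4-methoxy-3-(triisopropylsilyloxy)phenyl]-8-(3-methylbut-2-en-1-yl)chroman-4-one, via ortho-dienone 13 (not isolated), via para-dienone 14 (not isolated)
Conditions: Eu(fod)3 (10 mol %), NaHCO3, PhCl, 85 °C
Reagents that add atoms: none
Why: In this aromatic Claisen–Cope sequence, chelation of trivalent europium between C4=O and O5 accelerates the [3,3] shift of the prenyl ether to C6 (the only free ortho position, giving dienone 13 with a reversed prenyl group), a second [3,3] (Cope) shift relays the unit to the para position C8 as a normal prenyl group (14), and enolisation restores ring A with the chelated 5-OH, C2 not being involved.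

Step 10
Reactants: 15 (2S)-5-hydroxy-7-methoxy-2-[4-methoxy-3-(triisopropylsilyloxy)phenyl]-8-(3-methylbut-2-en-1-yl)chroman-4-one
Product: 16 (2S)-5-hydroxy-2-(3-hydroxy-4-methoxyphenyl)-7-methoxy-8-(3-methylbut-2-en-1-yl)chroman-4-one (target)
Conditions: TBAF, AcOH, THF, 0 °C
Reagents that add atoms: none
Why: Fluoride cleaves the aryl silyl ether through the strong Si–F bond, while AcOH buffering keeps the medium non-basic so that the base-labile flavanone should keep its C2 configuration and the prenyl alkene stays untouched.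

**Compound list**

1 | isovanillin (3-hydroxy-4-methoxybenzaldehyde) | O=Cc1ccc(OC)c(O)c1 | starting material
2 | 4-methoxy-3-(triisopropylsilyloxy)benzaldehyde | O=Cc1ccc(OC)c(O[Si](C(C)C)(C(C)C)C(C)C)c1 | intermediate
3 | [4-methoxy-3-(triisopropylsilyloxy)phenyl]methanol | OCc1ccc(OC)c(O[Si](C(C)C)(C(C)C)C(C)C)c1 | intermediate
4 | 4-methoxy-3-(triisopropylsilyloxy)benzyl bromide | BrCc1ccc(OC)c(O[Si](C(C)C)(C(C)C)C(C)C)c1 | intermediate
5 | 1-(2,6-dihydroxy-4-methoxyphenyl)ethanone | CC(=O)c1c(O)cc(OC)cc1O | starting material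
6 | 1-{4-methoxy-2,6-bis[(4-methoxy-3-(triisopropylsilyloxy)benzyl)oxy]phenyl}ethanone | CC(=O)c1c(OCc2ccc(OC)c(O[Si](C(C)C)(C(C)C)C(C)C)c2)cc(OC)cc1OCc1ccc(OC)c(O[Si](C(C)C)(C(C)C)C(C)C)c1 | intermediate
7 | 4,4,4-trifluoro-1-{4-methoxy-2,6-bis[(4-methoxy-3-(triisopropylsilyloxy)benzyl)oxy]phenyl}butane-1,3-dione | O=C(CC(=O)C(F)(F)F)c1c(OCc2ccc(OC)c(O[Si](C(C)C)(C(C)C)C(C)C)c2)cc(OC)cc1OCc1ccc(OC)c(O[Si](C(C)C)(C(C)C)C(C)C)c1 | intermediate
8 | 2-diazo-1-{4-methoxy-2,6-bis[(4-methoxy-3-(triisopropylsilyloxy)benzyl)oxy]phenyl}ethanone | [N-]=[N+]=CC(=O)c1c(OCc2ccc(OC)c(O[Si](C(C)C)(C(C)C)C(C)C)c2)cc(OC)cc1OCc1ccc(OC)c(O[Si](C(C)C)(C(C)C)C(C)C)c1 | intermediate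
9 | (2S)-7-methoxy-5-{[4-methoxy-3-(triisopropylsilyloxy)benzyl]oxy}-2-[4-methoxy-3-(triisopropylsilyloxy)phenyl]chroman-4-one | COc1ccc([C@@H]2CC(=O)c3c(OCc4ccc(OC)c(O[Si](C(C)C)(C(C)C)C(C)C)c4)cc(OC)cc3O2)cc1O[Si](C(C)C)(C(C)C)C(C)C | intermediate
10 | (2S)-5-hydroxy-7-methoxy-2-[4-methoxy-3-(triisopropylsilyloxy)phenyl]chroman-4-one | COc1ccc([C@@H]2CC(=O)c3c(O)cc(OC)cc3O2)cc1O[Si](C(C)C)(C(C)C)C(C)C | intermediate
11 | 3-methylbut-2-en-1-ol (prenol) | CC(C)=CCO | starting material
12 | (2S)-7-methoxy-2-[4-methoxy-3-(triisopropylsilyloxy)phenyl]-5-[(3-methylbut-2-en-1-yl)oxy]chroman-4-one | COc1ccc([C@@H]2CC(=O)c3c(OCC=C(C)C)cc(OC)cc3O2)cc1O[Si](C(C)C)(C(C)C)C(C)C | intermediate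
13 | (2S)-7-methoxy-2-[4-methoxy-3-(triisopropylsilyloxy)phenyl]-6-(2-methylbut-3-en-2-yl)-2,3-dihydro-4H-chromene-4,5(6H)-dione (C6 configuration not defined) | COc1ccc([C@@H]2CC(=O)C3=C(O2)C=C(OC)C(C(C)(C)C=C)C3=O)cc1O[Si](C(C)C)(C(C)C)C(C)C | intermediate
14 | (2S)-7-methoxy-2-[4-methoxy-3-(triisopropylsilyloxy)phenyl]-8-(3-methylbut-2-en-1-yl)-2,3-dihydro-4H-chromene-4,5(8H)-dione (C8 configuration not defined) | COc1ccc([C@@H]2CC(=O)C3=C(O2)C(CC=C(C)C)C(OC)=CC3=O)cc1O[Si](C(C)C)(C(C)C)C(C)C | intermediate
15 | (2S)-5-hydroxy-7-methoxy-2-[4-methoxy-3-(triisopropylsilyloxy)phenyl]-8-(3-methylbut-2-en-1-yl)chroman-4-one | COc1ccc([C@@H]2CC(=O)c3c(O)cc(OC)c(CC=C(C)C)c3O2)cc1O[Si](C(C)C)(C(C)C)C(C)C | intermediate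
16 | (2S)-5-hydroxy-2-(3-hydroxy-4-methoxyphenyl)-7-methoxy-8-(3-methylbut-2-en-1-yl)chroman-4-one | COc1ccc([C@@H]2CC(=O)c3c(O)cc(OC)c(CC=C(C)C)c3O2)cc1O | target

**Step count and risks**

Total steps: 10. Longest linear sequence: 10 steps (1 to 16).

Steps most likely to fail:

Step 6. The carbenoid may be diverted into oxonium-ylide formation at the ether oxygen followed by a [1,2]-benzyl shift, or into carbene dimerisation, and the catalyst may discriminate the enantiotopic benzylic hydrogens insufficiently. The fallback sets out from 5 and comes back at 10, forming the C2–aryl bond instead. Acetophenone 5 would be condensed with N,N-dimethylformamide dimethyl acetal (toluene, 90 °C) to the enaminone (E)-3-(dimethylamino)-1-(2,6-dihydroxy-4-methoxyphenyl)prop-2-en-1-one F1, which on treatment with aqueous HCl in CH2Cl2 should cyclise with loss of dimethylamine to 5-hydroxy-7-methoxy-4H-chromen-4-one F2. In parallel, commercial 5-bromo-2-methoxyphenol would be silylated (TIPSCl, imidazole, DMF) to (5-bromo-2-methoxyphenoxy)triisopropylsilane F3 and converted by bromine–lithium exchange (n-BuLi, THF, −78 °C), B(OiPr)3 and aqueous work-up into [4-methoxy-3-(triisopropylsilyloxy)phenyl]boronic acid F4. Rhodium-catalysed asymmetric 1,4-addition of F4 to F2 ([Rh(OH)(cod)]2 with a chiral electron-poor biaryl bisphosphine of the MeO-BIPHEP type, toluene/H2O, rt; ligand antipode chosen for (S)) should then give 10, and steps 8 to 10 would follow unchanged.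

Step 9. The relay may stop after the first [3,3] shift through enolisation at C6, and the configuration at C2 may erode through Lewis-acid-assisted ring opening at 85 °C. The fallback sets out from 9 and comes back at 15, replacing the sigmatropic relay by halogenation and cross-coupling. Iodination of 9 with N-iodosuccinimide (cat. CF3CO2H, MeCN, 0 °C) should occur on ring A at C8, the less hindered of its two free positions, to give (2S)-8-iodo-7-methoxy-5-{[4-methoxy-3-(triisopropylsilyloxy)benzyl]oxy}-2-[4-methoxy-3-(triisopropylsilyloxy)phenyl]chroman-4-one F5; the regiochemistry would have to be confirmed. Stille coupling with tributyl(3-methylbut-2-en-1-yl)stannane (Pd(PPh3)4, DMF, 90 °C) should give (2S)-7-methoxy-5-{[4-methoxy-3-(triisopropylsilyloxy)benzyl]oxy}-2-[4-methoxy-3-(triisopropylsilyloxy)phenyl]-8-(3-methylbut-2-en-1-yl)chroman-4-one F6. Chelation-directed cleavage of the benzyl ether on O5 (MgBr2·OEt2, Me2S, CH2Cl2, rt), which spares the prenyl alkene, should then give 15.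

Step 7. Over-reduction may compete with removal of the benzyl group, either as hydrogenolytic opening of the cyclic benzylic C2–O1 bond or as reduction of the aryl ketone. The fallback sets out from 9 and comes back at 10, replacing reduction by Lewis-acid heterolysis. MgBr2·OEt2 with Me2S in CH2Cl2 at rt should chelate C4=O and O5, ionise only the O5–CH2 bond and trap the benzyl cation as its dimethylsulfonium salt. No compound outside the list would be made (entry F0).

Further compounds
F1 | step 6 | (E)-3-(dimethylamino)-1-(2,6-dihydroxy-4-methoxyphenyl)prop-2-en-1-one | CN(C)/C=C/C(=O)c1c(O)cc(OC)cc1O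
F2 | step 6 | 5-hydroxy-7-methoxy-4H-chromen-4-one | O=C1C=COc2cc(OC)cc(O)c12
F3 | step 6 | (5-bromo-2-methoxyphenoxy)triisopropylsilane | COc1ccc(Br)cc1O[Si](C(C)C)(C(C)C)C(C)C
F4 | step 6 | [4-methoxy-3-(triisopropylsilyloxy)phenyl]boronic acid | COc1ccc(B(O)O)cc1O[Si](C(C)C)(C(C)C)C(C)C
F5 | step 9 | (2S)-8-iodo-7-methoxy-5-{[4-methoxy-3-(triisopropylsilyloxy)benzyl]oxy}-2-[4-methoxy-3-(triisopropylsilyloxy)phenyl]chroman-4-one | COc1ccc([C@@H]2CC(=O)c3c(OCc4ccc(OC)c(O[Si](C(C)C)(C(C)C)C(C)C)c4)cc(OC)c(I)c3O2)cc1O[Si](C(C)C)(C(C)C)C(C)C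
F6 | step 9 | (2S)-7-methoxy-5-{[4-methoxy-3-(triisopropylsilyloxy)benzyl]oxy}-2-[4-methoxy-3-(triisopropylsilyloxy)phenyl]-8-(3-methylbut-2-en-1-yl)chroman-4-one | COc1ccc([C@@H]2CC(=O)c3c(OCc4ccc(OC)c(O[Si](C(C)C)(C(C)C)C(C)C)c4)cc(OC)c(CC=C(C)C)c3O2)cc1O[Si](C(C)C)(C(C)C)C(C)C
F0 | step 7 | none | none
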